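Readings and results are simulated from invented constants; the scatter is artificial.

In Wednesday's run the solid substrate is lost faster than target appears: at 12.0 h the solid reads 18% and target 2%. So we order the flask by its times, the shortest first.

| setting | Thursday's | Wednesday's | oak | birch | cedar |
|---|---|---|---|---|---|
| solid substrate | 0.081 M | 0.081 M | 0.081 M | 0.081 M | 0.081 M |
| free catalyst | 11 mM | 24 mM | 16 mM | 16 mM | 16 mM |
| temperature | −25 °C | 10 °C | 40 °C | −20 °C | 10 °C |
| remark | run made earlier | run made earlier |  |  |  |
| time |  |  | 20 h | 20 h | 20 h |

- Thursday's (time / h: target / %, solid substrate / %): 72.0: 0, 34; 144: 0, 32; 192: 0, 32; 288: 0, 30; 360: 1, 29; 480: 1, 29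
- Wednesday's (time / h: target / %, solid substrate / %): 4.00: 1, 45; 12.0: 2, 18; 25.0: 19, 8; 40.0: 25, 0; 48.0: 30, 3; 72.0: 44, 0; 96.0: 64, 0

(readings scatter by 2 percentage points)

- which flask leads in amount of target, in percent of the solid substrate charged ("all alike" within 1.5 percentage points) (oak / birch / cedar / all alike)
- how much target is there at the end, in percent of the solid substrate charged: oak
- how much target is there at the end, in percent of the solid substrate charged: birch
- how much target is there at the end, in percent of the solid substrate charged: cedar

- solid substrate is a solid; its amount is given per volume of the solution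
- the numbers in the tables scatter by 2 percentage points (one standard deviation)
- at the start none of the solid substrate is in solution
- what has only dissolved of solid substrate counts as not reacted

First rung, at 10 °C. Between 4.00 h and 12.0 h, Wednesday's solid reading falls with a time constant of

8.73 h.

Second rung. Later, target climbs steadily. We carry the round time (the turnover time): the time in which each charged catalyst makes one target on average. From 40.0 h to 96.0 h it is

42.5 h,

longer than the solid's time.

Third rung. At 16 mM, the charge needs

5.06 rounds, or 215 h at 10 °C.

Cedar has 20 h, which is shorter, so we reckon 9.29% target there.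

Temperature. Thursday's last target reading, 1%, lies within the scatter, so its round time of 6520 h is rough. Set against Wednesday's, it gives an activation energy of 84.0 kJ/mol. Then:

oak: round time 1.39 h, the charge needs 7.03 h

birch: round time 2920 h, target 0.135%

Oak's need is shorter than 20 h, and its round time is the shortest of the three, so we expect it to lead if its catalyst lasts.

The forecast names oak: 88% (55% to 100%), birch 0% (0% to 1%), cedar 4% (1% to 10%). It calls cedar “still in the lag”, and our cedar figure stands above its one.

The flask gives 89.7% in oak, 0.0234% in birch and 8.07% in cedar, so oak leads, as forecast. At 20.0 h, 84.9% of oak's catalyst is spent catalyst. Oak's target amounts to 4.54 rounds per charged catalyst, an average round of 4.41 h, longer than our 1.39 h.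

    starting material + free catalyst ⇌ catalyst intermediate (K = 620 /M, k = 0.0220 /M/s, Ea = 51.0 kJ/mol, ΔH = −23.0 kJ/mol)
    catalyst intermediate → free catalyst + target (k = 4.20 × 10⁻⁴ /s, Ea = 95.0 kJ/mol)
    solid substrate ⇌ starting material, rate k3*(cs3 - [starting material]) while solid is left; crystals form when [starting material] > cs3 (solubility = 45.0 mM, k = 1.30 × 10⁻⁴ /s)
    2 free catalyst → spent catalyst (k = 0.00870 /M/s, Ea = 69.0 kJ/mol)
    (constants at 40 °C)

Second flask: oak's charge at 15 °C. The round time comes to 22.9 h, which gives 17.3% target in 20 h. The computed result is 15.7%.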